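**Retrosynthetic overview**
- The C8 ester and the free C6 hydroxyl come from a macrocyclic alcohol in which only the C8 hydroxyl is free (C6 is a silyl ether).
- The ten-membered carbocycle is closed last, at C9–C10, by a proposed nickel-catalysed reductive coupling of a (Z)-alkenyl iodide with a terminal epoxide; this also releases the C8 hydroxyl.
- C8 comes from hydroxyl-directed epoxidation of a homoallylic alcohol; C6 and C7 come from an anti-selective (E)-γ-isopropylallylboration of a cis-epoxy aldehyde.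
- The cis C4–C5 epoxide comes from Sharpless epoxidation of nerol (its Z-alkene is kept); the Z C1=C10 alkene comes from ozonolysis of the prenyl end followed by Stork–Zhao olefination.
- Ring order: C4–C5 oxirane first, a sacrificial C8–C9 oxirane second, the ten-membered ring last.

Assumption: the SMILES is taken as written, which means a (Z)-C1=C10 alkene and a cis-fused 4,5-epoxide. Atom labels follow germacrane numbering (C4–C5 epoxide, C6 OH, C7 isopropyl, C8 ester, C9, C10(CH3)=C1, C2, C3).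

**Route**

Step 1
Reactants: 1 nerol
Product: 2 [(2R,3S)-3-methyl-3-(4-methylpent-3-en-1-yl)oxiran-2-yl]methanol
Conditions: Ti(OiPr)4 (10 mol %), D-(−)-diisopropyl tartrate (12 mol %), t-BuOOH, 4 Å MS, CH2Cl2, −20 °C
Reagents that add atoms: tert-butyl hydroperoxide CC(C)(C)OO
Why: Sharpless asymmetric epoxidation touches only the allylic alkene; the D-tartrate ligand delivers oxygen to the face that gives C4 (S) and C5 (R), and the Z-alkene of nerol becomes the cis-epoxide.

Step 2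
Reactants: 2 [(2R,3S)-3-methyl-3-(4-methylpent-3-en-1-yl)oxiran-2-yl]methanol
Product: 3 (2S,3S)-3-methyl-3-(4-methylpent-3-en-1-yl)oxirane-2-carbaldehyde
Conditions: Dess–Martin periodinane, NaHCO3, CH2Cl2, 0 to 23 °C; used crude
Reagents that add atoms: none
Why: Buffered Dess–Martin oxidation of a 2,3-epoxy alcohol gives the epoxy aldehyde without opening the epoxide; C5 cannot epimerise because it is an oxirane carbon (the descriptor changes only through priorities).

Step 3
Reactants: 4 (2E)-4-methylpent-2-ene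
Product: 7 dipropan-2-yl (4S,5S)-2-[(2E)-4-methylpent-2-en-1-yl]-1,3,2-dioxaborolane-4,5-dicarboxylate, via allylpotassium 5 (not isolated), via diisopropyl allylboronate 6 (not isolated)
Conditions: n-BuLi, KOt-Bu, THF, −78 to −50 °C; B(OiPr)3, −78 °C; 1 M HCl; D-(−)-diisopropyl tartrate, MgSO4, Et2O, 23 °C
Reagents that add atoms: triisopropyl borate CC(C)OB(OC(C)C)OC(C)C; diisopropyl D-tartrate CC(C)OC(=O)[C@@H](O)[C@H](O)C(=O)OC(C)C
Why: Schlosser metalation removes an allylic methyl proton and keeps the E geometry at low temperature, borylation occurs at the CH2 terminus, and transesterification gives the Roush-type tartrate (E)-allylboronate.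

Step 4
Reactants: 3 (2S,3S)-3-methyl-3-(4-methylpent-3-en-1-yl)oxirane-2-carbaldehyde; 7 dipropan-2-yl (4S,5S)-2-[(2E)-4-methylpent-2-en-1-yl]-1,3,2-dioxaborolane-4,5-dicarboxylate
Product: 9 (1R,2R)-1-[(2R,3S)-3-methyl-3-(4-methylpent-3-en-1-yl)oxiran-2-yl]-2-(propan-2-yl)but-3-en-1-ol, via tartrate borate ester 8 (not isolated)
Conditions: 4 Å MS, toluene, −78 °C, 12 h; then H2O, 23 °C
Reagents that add atoms: none
Why: Roush double-asymmetric allylboration through a closed chair transition state: the E-boronate gives the anti C6/C7 relationship, and the (S,S)-tartrate directs attack to the re face of the aldehyde (O > C5 > H), which sets C6 (R) and C7 and should be matched with the intrinsic erythro preference of the cis-epoxy aldehyde.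

Step 5
Reactants: 9 (1R,2R)-1-[(2R,3S)-3-methyl-3-(4-methylpent-3-en-1-yl)oxiran-2-yl]-2-(propan-2-yl)but-3-en-1-ol
Product: 10 (1R,2S)-3-methyl-1-[(2R,3S)-3-methyl-3-(4-methylpent-3-en-1-yl)oxiran-2-yl]-2-[(2S)-oxiran-2-yl]butan-1-ol
Conditions: VO(acac)2 (5 mol %), t-BuOOH (anhydrous, 1.5 equiv), CH2Cl2, 0 to 23 °C
Reagents that add atoms: tert-butyl hydroperoxide CC(C)(C)OO
Why: Hydroxyl-directed vanadium epoxidation of the homoallylic vinyl group through a chair-like vanadate transition state with the C6 substituent and the C7 isopropyl both equatorial (possible because they are anti) puts the new C8–O bond syn to C6–O; the remote prenyl alkene has no directing group and is left.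

Step 6
Reactants: 10 (1R,2S)-3-methyl-1-[(2R,3S)-3-methyl-3-(4-methylpent-3-en-1-yl)oxiran-2-yl]-2-[(2S)-oxiran-2-yl]butan-1-ol
Product: 11 triethyl{(1R,2R)-3-methyl-1-[(2R,3S)-3-methyl-3-(4-methylpent-3-en-1-yl)oxiran-2-yl]-2-[(2S)-oxiran-2-yl]butoxy}silane
Conditions: Et3SiCl, imidazole, DMAP (cat.), DMF, 0 to 23 °C
Reagents that add atoms: chlorotriethylsilane CC[Si](Cl)(CC)CC
Why: Standard silylation masks the C6 hydroxyl so that only the C8 hydroxyl released later is acylated; no stereocentre is touched (the C7 descriptor changes only through priorities).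

Step 7
Reactants: 11 triethyl{(1R,2R)-3-methyl-1-[(2R,3S)-3-methyl-3-(4-methylpent-3-en-1-yl)oxiran-2-yl]-2-[(2S)-oxiran-2-yl]butoxy}silane
Product: 13 3-{(2S,3R)-2-methyl-3-[(1R,2R)-3-methyl-2-[(2S)-oxiran-2-yl]-1-[(triethylsilyl)oxy]butyl]oxiran-2-yl}propanal, via secondary ozonide 12 (not isolated)
Conditions: O3, CH2Cl2, −78 °C; PPh3, −78 to 23 °C
Reagents that add atoms: ozone [O-][O+]=O
Why: Ozonolysis with reductive work-up cleaves the only remaining C=C (the prenyl alkene) to the C1 aldehyde and acetone; epoxides and the silyl ether are inert.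

Step 8
Reactants: 13 3-{(2S,3R)-2-methyl-3-[(1R,2R)-3-methyl-2-[(2S)-oxiran-2-yl]-1-[(triethylsilyl)oxy]butyl]oxiran-2-yl}propanal
Product: 14 triethyl{(1R,2R)-1-[(2R,3S)-3-[(3Z)-4-iodopent-3-en-1-yl]-3-methyloxiran-2-yl]-3-methyl-2-[(2S)-oxiran-2-yl]butoxy}silane
Conditions: [Ph3PCH2CH3]I, n-BuLi, THF, 23 °C; I2, −78 °C; NaN(SiMe3)2, −78 to −20 °C; then 13, −78 to −20 °C
Reagents that add atoms: ethyltriphenylphosphonium iodide CC[P+](c1ccccc1)(c1ccccc1)c1ccccc1.[I-]; iodine II
Why: Stork–Zhao Wittig olefination with the α-iodo ylide Ph3P=C(I)CH3 gives the (Z)-2-iodoalk-2-ene under kinetic control (iodine cis to C2), which fixes the C1=C10 geometry before ring closure.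

Step 9
Reactants: 14 triethyl{(1R,2R)-1-[(2R,3S)-3-[(3Z)-4-iodopent-3-en-1-yl]-3-methyloxiran-2-yl]-3-methyl-2-[(2S)-oxiran-2-yl]butoxy}silane
Product: 16 (1R,2R,3R,4R,6Z,10S)-6,10-dimethyl-3-(propan-2-yl)-2-[(triethylsilyl)oxy]-11-oxabicyclo[8.1.0]undec-6-en-4-ol, via iodohydrin 15 (not isolated)
Conditions: NiBr2(dme) (20 mol %), 4,4'-di-tert-butyl-2,2'-bipyridine (24 mol %), NaI (0.5 equiv), Et3N·HCl (1.5 equiv), Mn powder (3 equiv), DMPU, 25 °C, 14 added over 12 h to 2 mM
Reagents that add atoms: none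
Why: Proposed new method: an intramolecular nickel-catalysed reductive cross-electrophile coupling of a (Z)-alkenyl iodide with a terminal epoxide that closes the ten-membered carbocycle; iodide (with Et3NH+ as proton donor) opens only the unhindered monosubstituted oxirane at C9 to give iodohydrin 15 without touching C8, zerovalent nickel adds to the C10–I bond with retention of the Z geometry, monovalent nickel abstracts iodine from C9, the primary C9 radical is captured by the alkenylnickel centre in the same molecule, and reductive elimination from trivalent nickel forms C9–C10 while Mn returns the catalyst, so the step forms the ring and unveils the C8 hydroxyl in one operation; high dilution with slow addition should favour ring closure over dimerisation and the Z-alkene plus cis-epoxide act as turn elements; the closest known reaction type is the intermolecular nickel-catalysed reductive coupling of aryl or alkenyl halides with terminal epoxides under iodide co-catalysis.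

Step 10
Reactants: 16 (1R,2R,3R,4R,6Z,10S)-6,10-dimethyl-3-(propan-2-yl)-2-[(triethylsilyl)oxy]-11-oxabicyclo[8.1.0]undec-6-en-4-ol; 17 3,4,5-trimethoxybenzoyl chloride
Product: 18 (1R,2R,3R,4R,6Z,10S)-6,10-dimethyl-3-(propan-2-yl)-2-[(triethylsilyl)oxy]-11-oxabicyclo[8.1.0]undec-6-en-4-yl 3,4,5-trimethoxybenzoate
Conditions: Et3N, DMAP, CH2Cl2, 0 to 23 °C
Reagents that add atoms: none
Why: DMAP-catalysed acyl transfer esterifies the only free hydroxyl (C8) with retention of configuration.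

Step 11
Reactants: 18 (1R,2R,3R,4R,6Z,10S)-6,10-dimethyl-3-(propan-2-yl)-2-[(triethylsilyl)oxy]-11-oxabicyclo[8.1.0]undec-6-en-4-yl 3,4,5-trimethoxybenzoate
Product: 19 (1R,2R,3S,4R,6Z,10S)-2-hydroxy-6,10-dimethyl-3-(propan-2-yl)-11-oxabicyclo[8.1.0]undec-6-en-4-yl 3,4,5-trimethoxybenzoate
Conditions: Bu4NF, AcOH (1:1), THF, 0 °C
Reagents that add atoms: none
Why: Fluoride desilylation buffered with acetic acid frees the C6 hydroxyl while avoiding base-induced 1,3-acyl migration and acid-induced transannular opening of the epoxide; no stereocentre is touched.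

**Compound list**
1 | nerol, (2Z)-3,7-dimethylocta-2,6-dien-1-ol | CC(C)=CCC/C(C)=C\CO | starting material
2 | [(2R,3S)-3-methyl-3-(4-methylpent-3-en-1-yl)oxiran-2-yl]methanol (cis-epoxide, (2R,3S)-2,3-epoxynerol) | CC(C)=CCC[C@]1(C)O[C@@H]1CO | intermediate
3 | (2S,3S)-3-methyl-3-(4-methylpent-3-en-1-yl)oxirane-2-carbaldehyde | CC(C)=CCC[C@]1(C)O[C@@H]1C=O | intermediate
4 | (2E)-4-methylpent-2-ene | C/C=C/C(C)C | starting material
5 | [(2E)-4-methylpent-2-en-1-yl]potassium | CC(C)/C=C/C[K] | intermediate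
6 | dipropan-2-yl [(2E)-4-methylpent-2-en-1-yl]boronate | CC(C)/C=C/CB(OC(C)C)OC(C)C | intermediate
7 | dipropan-2-yl (4S,5S)-2-[(2E)-4-methylpent-2-en-1-yl]-1,3,2-dioxaborolane-4,5-dicarboxylate | CC(C)/C=C/CB1O[C@H](C(=O)OC(C)C)[C@@H](C(=O)OC(C)C)O1 | intermediate
8 | dipropan-2-yl (4S,5S)-2-{[(1R,2R)-1-[(2R,3S)-3-methyl-3-(4-methylpent-3-en-1-yl)oxiran-2-yl]-2-(propan-2-yl)but-3-en-1-yl]oxy}-1,3,2-dioxaborolane-4,5-dicarboxylate (borate ester of 9) | CC(C)=CCC[C@]1(C)O[C@@H]1[C@H](OB2O[C@H](C(=O)OC(C)C)[C@@H](C(=O)OC(C)C)O2)[C@@H](C=C)C(C)C | intermediate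
9 | (1R,2R)-1-[(2R,3S)-3-methyl-3-(4-methylpent-3-en-1-yl)oxiran-2-yl]-2-(propan-2-yl)but-3-en-1-ol | CC(C)=CCC[C@]1(C)O[C@@H]1[C@H](O)[C@@H](C=C)C(C)C | intermediate
10 | (1R,2S)-3-methyl-1-[(2R,3S)-3-methyl-3-(4-methylpent-3-en-1-yl)oxiran-2-yl]-2-[(2S)-oxiran-2-yl]butan-1-ol | CC(C)=CCC[C@]1(C)O[C@@H]1[C@H](O)[C@@H]([C@H]2CO2)C(C)C | intermediate
11 | triethyl{(1R,2R)-3-methyl-1-[(2R,3S)-3-methyl-3-(4-methylpent-3-en-1-yl)oxiran-2-yl]-2-[(2S)-oxiran-2-yl]butoxy}silane | CC(C)=CCC[C@]1(C)O[C@@H]1[C@H](O[Si](CC)(CC)CC)[C@@H]([C@H]2CO2)C(C)C | intermediate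
12 | 3,3-dimethyl-5-(2-{(2S,3R)-2-methyl-3-[(1R,2R)-3-methyl-2-[(2S)-oxiran-2-yl]-1-[(triethylsilyl)oxy]butyl]oxiran-2-yl}ethyl)-1,2,4-trioxolane (secondary ozonide, both epimers at the trioxolane CH) | CC1(C)OOC(CC[C@]2(C)O[C@@H]2[C@H](O[Si](CC)(CC)CC)[C@@H]([C@H]3CO3)C(C)C)O1 | intermediate
13 | 3-{(2S,3R)-2-methyl-3-[(1R,2R)-3-methyl-2-[(2S)-oxiran-2-yl]-1-[(triethylsilyl)oxy]butyl]oxiran-2-yl}propanal | O=CCC[C@]1(C)O[C@@H]1[C@H](O[Si](CC)(CC)CC)[C@@H]([C@H]2CO2)C(C)C | intermediate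
14 | triethyl{(1R,2R)-1-[(2R,3S)-3-[(3Z)-4-iodopent-3-en-1-yl]-3-methyloxiran-2-yl]-3-methyl-2-[(2S)-oxiran-2-yl]butoxy}silane | I/C(C)=C\CC[C@]1(C)O[C@@H]1[C@H](O[Si](CC)(CC)CC)[C@@H]([C@H]2CO2)C(C)C | intermediate
15 | (2S,3R,4R)-1-iodo-4-[(2R,3S)-3-[(3Z)-4-iodopent-3-en-1-yl]-3-methyloxiran-2-yl]-3-(propan-2-yl)-4-[(triethylsilyl)oxy]butan-2-ol | I/C(C)=C\CC[C@]1(C)O[C@@H]1[C@H](O[Si](CC)(CC)CC)[C@@H]([C@H](O)CI)C(C)C | intermediate
16 | (1R,2R,3R,4R,6Z,10S)-6,10-dimethyl-3-(propan-2-yl)-2-[(triethylsilyl)oxy]-11-oxabicyclo[8.1.0]undec-6-en-4-ol | O[C@@H]1C/C(C)=C\CC[C@]2(C)O[C@@H]2[C@H](O[Si](CC)(CC)CC)[C@@H]1C(C)C | intermediate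
17 | 3,4,5-trimethoxybenzoyl chloride | COc1cc(C(Cl)=O)cc(OC)c1OC | starting material
18 | (1R,2R,3R,4R,6Z,10S)-6,10-dimethyl-3-(propan-2-yl)-2-[(triethylsilyl)oxy]-11-oxabicyclo[8.1.0]undec-6-en-4-yl 3,4,5-trimethoxybenzoate | COc1cc(C(=O)O[C@@H]2C/C(C)=C\CC[C@]3(C)O[C@@H]3[C@H](O[Si](CC)(CC)CC)[C@@H]2C(C)C)cc(OC)c1OC | intermediate
19 | (1R,2R,3S,4R,6Z,10S)-2-hydroxy-6,10-dimethyl-3-(propan-2-yl)-11-oxabicyclo[8.1.0]undec-6-en-4-yl 3,4,5-trimethoxybenzoate (CNP0260213.10) | COc1cc(C(=O)O[C@@H]2C/C(C)=C\CC[C@]3(C)O[C@@H]3[C@H](O)[C@@H]2C(C)C)cc(OC)c1OC | target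

**Step count**
Total steps: 11. Longest linear sequence: 10 steps (nerol through steps 1, 2 and 4–11); step 3 is a one-step side branch for the boronate.

**Three steps most likely to fail**

Step 9, the proposed nickel macrocyclisation. It is untested and could give oligomers, simple reduction of the C–I bond, or attack on the wrong epoxide. The fallback uses known chemistry, sets out from aldehyde 13 and comes back at macrocyclic alcohol 16. Wittig methylenation of 13 (Ph3P=CH2, THF, −78 to 0 °C) gives the terminal alkene F1. CH2=C(CH3)MgBr with CuI (10 mol %) in THF at −30 °C opens the monosubstituted epoxide at its CH2 end and gives the diene alcohol F2, which already has the C9–C10 bond and the free C8 hydroxyl. Ring-closing metathesis with the second-generation Hoveyda–Grubbs catalyst RuCl2(SIMes)(=CH-C6H4-2-OiPr) (10 mol %, toluene, 1 mM, 80 °C) then forms C1=C10 and gives 16 with loss of ethylene. In this fallback the Z geometry rests on ring strain and not on design, so an E isomer may have to be separated.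

Step 8, the Stork–Zhao olefination. Yields are typically modest, some E isomer and some non-iodinated alkene form, and LiI may begin to open the terminal epoxide (harmless, since that product is iodohydrin 15). The fallback sets out from 13 and comes back at 16. Ramirez dibromo-olefination (CBr4, PPh3, 2,6-lutidine, CH2Cl2, 0 °C) gives the 1,1-dibromoalkene F3. Negishi coupling with CH3ZnCl (PdCl2(DPEphos) 5 mol %, THF, 0 to 23 °C) replaces only the bromine trans to the chain and gives the (Z)-alkenyl bromide F4, with bromine cis to C2. F4 is then taken through the conditions of step 9, where it forms the bromoalkenyl iodohydrin F5 and closes to 16.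

Step 5, the directed epoxidation. A terminal homoallylic alkene reacts slowly, the diastereoselectivity rests on a transition-state model, and the prenyl alkene must stay untouched. The fallback sets out from 9 and comes back at 14; it sets C8 by carbonate delivery instead of metal-directed oxygen transfer. Alcohol 9 is converted into the tert-butyl carbonate F6 (Boc2O, DMAP, MeCN). Ozonolysis with one equivalent of ozone from a titrated solution in CH2Cl2–pyridine at −78 °C cleaves the trisubstituted alkene in preference to the vinyl group and gives the aldehyde F7 directly. Stork–Zhao olefination as in step 8 gives the (Z)-alkenyl iodide F8. IBr in toluene at −85 °C effects the Bartlett–Smith iodocarbonate cyclisation through an all-equatorial chair and gives the six-membered cyclic iodocarbonate F9, with C8–O syn to C6–O. K2CO3 in MeOH cleaves the carbonate and closes the terminal epoxide to give the epoxy alcohol F10, and silylation as in step 6 gives 14.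

**Further compounds**
F1 | step 9 | triethyl{(1R,2R)-1-[(2R,3S)-3-(but-3-en-1-yl)-3-methyloxiran-2-yl]-3-methyl-2-[(2S)-oxiran-2-yl]butoxy}silane | C=CCC[C@]1(C)O[C@@H]1[C@H](O[Si](CC)(CC)CC)[C@@H]([C@H]2CO2)C(C)C
F2 | step 9 | (4R,5R,6R)-6-[(2R,3S)-3-(but-3-en-1-yl)-3-methyloxiran-2-yl]-2-methyl-5-(propan-2-yl)-6-[(triethylsilyl)oxy]hex-1-en-4-ol | C=CCC[C@]1(C)O[C@@H]1[C@H](O[Si](CC)(CC)CC)[C@@H]([C@H](O)CC(C)=C)C(C)C
F3 | step 8 | {(1R,2R)-1-[(2R,3S)-3-(4,4-dibromobut-3-en-1-yl)-3-methyloxiran-2-yl]-3-methyl-2-[(2S)-oxiran-2-yl]butoxy}triethylsilane | BrC(Br)=CCC[C@]1(C)O[C@@H]1[C@H](O[Si](CC)(CC)CC)[C@@H]([C@H]2CO2)C(C)C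
F4 | step 8 | {(1R,2R)-1-[(2R,3S)-3-[(3Z)-4-bromopent-3-en-1-yl]-3-methyloxiran-2-yl]-3-methyl-2-[(2S)-oxiran-2-yl]butoxy}triethylsilane | Br/C(C)=C\CC[C@]1(C)O[C@@H]1[C@H](O[Si](CC)(CC)CC)[C@@H]([C@H]2CO2)C(C)C
F5 | step 8 | (2S,3R,4R)-4-[(2R,3S)-3-[(3Z)-4-bromopent-3-en-1-yl]-3-methyloxiran-2-yl]-1-iodo-3-(propan-2-yl)-4-[(triethylsilyl)oxy]butan-2-ol | Br/C(C)=C\CC[C@]1(C)O[C@@H]1[C@H](O[Si](CC)(CC)CC)[C@@H]([C@H](O)CI)C(C)C
F6 | step 5 | tert-butyl (1R,2R)-1-[(2R,3S)-3-methyl-3-(4-methylpent-3-en-1-yl)oxiran-2-yl]-2-(propan-2-yl)but-3-en-1-yl carbonate | CC(C)=CCC[C@]1(C)O[C@@H]1[C@H](OC(=O)OC(C)(C)C)[C@@H](C=C)C(C)C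
F7 | step 5 | tert-butyl (1R,2R)-1-[(2R,3S)-3-methyl-3-(3-oxopropyl)oxiran-2-yl]-2-(propan-2-yl)but-3-en-1-yl carbonate | O=CCC[C@]1(C)O[C@@H]1[C@H](OC(=O)OC(C)(C)C)[C@@H](C=C)C(C)C
F8 | step 5 | tert-butyl (1R,2R)-1-[(2R,3S)-3-[(3Z)-4-iodopent-3-en-1-yl]-3-methyloxiran-2-yl]-2-(propan-2-yl)but-3-en-1-yl carbonate | I/C(C)=C\CC[C@]1(C)O[C@@H]1[C@H](OC(=O)OC(C)(C)C)[C@@H](C=C)C(C)C
F9 | step 5 | (4S,5S,6R)-4-(iodomethyl)-6-[(2R,3S)-3-[(3Z)-4-iodopent-3-en-1-yl]-3-methyloxiran-2-yl]-5-(propan-2-yl)-1,3-dioxan-2-one | I/C(C)=C\CC[C@]1(C)O[C@@H]1[C@@H]2OC(=O)O[C@H](CI)[C@H]2C(C)C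
F10 | step 5 | (1R,2S)-1-[(2R,3S)-3-[(3Z)-4-iodopent-3-en-1-yl]-3-methyloxiran-2-yl]-3-methyl-2-[(2S)-oxiran-2-yl]butan-1-ol | I/C(C)=C\CC[C@]1(C)O[C@@H]1[C@H](O)[C@@H]([C@H]2CO2)C(C)C
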